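**Strategy.** The oxan-3-one ring (O1, quaternary C2, ketone C3, methylene C4, carbinol C5, gem-dimethyl C6) contains an aldol pair (C3–C4–C5–OH) and an acyloin-type pair (C3–C2–O1). Acetaldehyde is therefore inserted as a two-carbon linchpin into an acyclic aldehyde–β-alkoxycrotonate: its methyl carbon adds as an enamine to the aldehyde (C4–C5), then its carbonyl carbon, umpoled by a chiral carbene, closes the ring on the crotonate (C2–C3). Two organocatalysts set C5 and C2 independently in one flask. The acetate arm becomes an allyl group, which is joined by B-alkyl Suzuki coupling to an arene-bearing (Z)-iodo allylic alcohol; oxidation and desilylation finish the synthesis.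

Key step: step 3

Remark on the chemistry (assumption): the sense of induction of each chiral organocatalyst (step 3 and its fallback) is assigned from its accepted transition-state model, and if one proves opposite its commercially available antipode is used with no other change; the fallback aldol is written for whichever of the two commercial BINOL enantiomers gives F1; the carbinol made in step 10 is carried as a racemate (later a pair of epimers) because step 14 oxidises it.

**Ring fragment**

Step 1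
Reactants: 1 methyl 2-hydroxy-2-methylpropanoate; 2 ethyl buta-2,3-dienoate
Product: 3 ethyl (2E)-3-[(1-methoxy-2-methyl-1-oxopropan-2-yl)oxy]but-2-enoate
Conditions: DABCO (20 mol %), MeCN, rt
Reagents that add atoms: none
Why: Tertiary-amine-catalysed oxa-Michael addition of the hydroxy ester to the central allene carbon, the first-formed 3-alkoxybut-3-enoate isomerising to the conjugated, thermodynamically preferred E-crotonate.

Step 2
Reactants: 3 ethyl (2E)-3-[(1-methoxy-2-methyl-1-oxopropan-2-yl)oxy]but-2-enoate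
Product: 4 ethyl (2E)-3-[(2-methyl-1-oxopropan-2-yl)oxy]but-2-enoate
Conditions: iBu2AlH (1.05 equiv), CH2Cl2, −78 °C; aq. KNaC4H4O6
Reagents that add atoms: none
Why: Partial ester reduction, in which the α-alkoxy methyl ester forms a chelated tetrahedral aluminate that survives to work-up and is much more electrophilic than the donor-deactivated vinylogous carbonate ester.

Step 3
Reactants: 4 ethyl (2E)-3-[(2-methyl-1-oxopropan-2-yl)oxy]but-2-enoate; 5 acetaldehyde
Product: 7 ethyl 2-[(2R,5S)-5-hydroxy-2,6,6-trimethyl-3-oxooxan-2-yl]acetate, via hydroxy aldehyde 6 (not isolated)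
Conditions: (R)-α,α-bis[3,5-bis(trifluoromethyl)phenyl]-2-pyrrolidinemethanol (10 mol %), MeCHO (5 equiv), DMF, 4 °C; excess MeCHO evaporated; then (5aS,10bR)-2-(pentafluorophenyl)-5a,10b-dihydro-4H,6H-indeno[2,1-b][1,2,4]triazolo[4,3-d][1,4]oxazinium tetrafluoroborate (20 mol %), iPr2NEt (20 mol %), toluene, 23 °C
Reagents that add atoms: none
Why: The amine forms the enamine of acetaldehyde, whose α-carbon adds to the non-enolisable, α-alkoxy-activated aldehyde 4 (C4–C5, enamine cross-aldol), and after removal of excess acetaldehyde the triazolylidene turns the new aldehyde into a Breslow intermediate whose former carbonyl carbon adds to the β-carbon of the tethered β-alkoxycrotonate (C2–C3, intramolecular Stetter reaction). The closest known reaction types are amine/carbene relay cascades and Stetter closures onto oxygen-tethered β,β-disubstituted acrylates that create oxygen-bearing quaternary centres. The oxanone ring closes in the 6-exo-trig mode, assisted by the gem-dimethyl group. C5 is set by the prolinol (hydrogen-bond-directed Si-face attack on 4) and C2 by the chiral triazolium, which selects the face of the E-acceptor, so both centres are reagent-controlled and the cis relation of 5-OH and the acetate arm does not rest on substrate bias. The step needs chemoselectivity (acetaldehyde as donor only, no benzoin), secured by the absence of α-hydrogens in 4 and by stripping acetaldehyde before the carbene is generated, and regioselective acyl transfer to the β-carbon, secured by the polarisation of the vinylogous carbonate and the tether length. The weak amine base keeps the β-hydroxy aldehyde from retro-aldol, dehydration and oxa-Michael closure to a dioxolane.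

Step 4
Reactants: 7 ethyl 2-[(2R,5S)-5-hydroxy-2,6,6-trimethyl-3-oxooxan-2-yl]acetate
Product: 8 ethyl 2-[(2R,5S)-2,6,6-trimethyl-3,5-bis(triethylsilyloxy)-5,6-dihydro-2H-pyran-2-yl]acetate
Conditions: Et3SiOTf (2.5 equiv), Et3N, CH2Cl2, −78 to 0 °C
Reagents that add atoms: triethylsilyl trifluoromethanesulfonate, CC[Si](CC)(CC)OS(=O)(=O)C(F)(F)F
Why: Silylation with soft enolisation, which caps the alcohol and converts the ketone (enolisable only toward C4) into its silyl enol ether, masking the carbonyl and the β-elimination pathway for the hydride, ylide, borane and base steps that follow without touching either stereocentre.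

Step 5
Reactants: 8 ethyl 2-[(2R,5S)-2,6,6-trimethyl-3,5-bis(triethylsilyloxy)-5,6-dihydro-2H-pyran-2-yl]acetate
Product: 9 2-[(2R,5S)-2,6,6-trimethyl-3,5-bis(triethylsilyloxy)-5,6-dihydro-2H-pyran-2-yl]acetaldehyde
Conditions: iBu2AlH (1.1 equiv), CH2Cl2, −78 °C; aq. KNaC4H4O6
Reagents that add atoms: none
Why: Partial reduction of the ethyl ester to the aldehyde, possible now that the ring ketone is masked.

Step 6
Reactants: 9 2-[(2R,5S)-2,6,6-trimethyl-3,5-bis(triethylsilyloxy)-5,6-dihydro-2H-pyran-2-yl]acetaldehyde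
Product: 10 (2R,5S)-2,6,6-trimethyl-2-(prop-2-en-1-yl)-3,5-bis(triethylsilyloxy)-5,6-dihydro-2H-pyran
Conditions: Ph3PCH3Br, KN(SiMe3)2, THF, 0 °C; then 9, −78 to 0 °C
Reagents that add atoms: methyltriphenylphosphonium bromide, C[P+](c1ccccc1)(c1ccccc1)c1ccccc1.[Br-]
Why: Wittig methylenation, fast enough at low temperature to outrun E1cB opening of the β-alkoxy aldehyde, should give the terminal alkene needed for hydroboration.

**Arene fragment**

Step 7
Reactants: 11 4-methoxy-3-methylphenol
Product: 12 (4-methoxy-3-methylphenoxy)tri(propan-2-yl)silane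
Conditions: iPr3SiCl, imidazole, DMF, rt
Reagents that add atoms: chlorotri(propan-2-yl)silane, CC(C)[Si](Cl)(C(C)C)C(C)C
Why: Silylation of the phenol with a bulky, non-coordinating group that shields its own ortho positions in the next step.

Step 8
Reactants: 12 (4-methoxy-3-methylphenoxy)tri(propan-2-yl)silane
Product: 14 {2-methoxy-3-methyl-5-[tri(propan-2-yl)silyloxy]phenyl}methanol, via aryllithium 13 (not isolated)
Conditions: nBuLi, TMEDA, Et2O, 0 °C to rt; (CH2O)n, −78 °C to rt
Reagents that add atoms: paraformaldehyde (formaldehyde), C=O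
Why: Directed ortho-metalation, in which the methoxy group directs lithiation to its only free ortho position (the other carries the methyl group) while the hindered silyloxy group is a poor director, followed by trapping with formaldehyde.

Step 9
Reactants: 14 {2-methoxy-3-methyl-5-[tri(propan-2-yl)silyloxy]phenyl}methanol
Product: 15 [3-(chloromethyl)-4-methoxy-5-methylphenoxy]tri(propan-2-yl)silane
Conditions: SOCl2, pyridine, CH2Cl2, 0 °C
Reagents that add atoms: thionyl chloride, ClS(Cl)=O
Why: Chlorination of the electron-rich benzylic alcohol through its chlorosulfite, buffered by pyridine.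

Step 10
Reactants: 16 but-2-ynal; 17 3-bromoprop-1-yne
Product: 19 hepta-1,5-diyn-3-ol (racemic), via allenylzinc bromide 18 (not isolated)
Conditions: Zn dust, THF, 0 °C to rt; aq. NH4Cl
Reagents that add atoms: none
Why: Barbier-type propargylation, in which the allenylzinc bromide adds through its γ-carbon (SE2') to the aldehyde carbonyl and should give the homopropargylic alcohol.

Step 11
Reactants: 19 hepta-1,5-diyn-3-ol (racemic); 15 [3-(chloromethyl)-4-methoxy-5-methylphenoxy]tri(propan-2-yl)silane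
Product: 21 (6E)-8-{2-methoxy-3-methyl-5-[tri(propan-2-yl)silyloxy]phenyl}-6-methyloct-6-en-2-yn-4-ol (racemic), via alkenylalane 20 (not isolated)
Conditions: AlMe3 (3 equiv), Cp2ZrCl2 (0.25 equiv), CH2Cl2, 0 °C to rt; volatiles removed; then 15, Pd(PPh3)4 (5 mol %), THF, rt
Reagents that add atoms: trimethylaluminium, C[Al](C)C
Why: Negishi carboalumination of the terminal alkyne only (internal alkynes react far more slowly) adds methyl and aluminium syn, and Pd(PPh3)4-catalysed cross-coupling of the alkenylalane with the benzylic chloride proceeds with retention, fixing the 6E trisubstituted alkene.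

Step 12
Reactants: 21 (6E)-8-{2-methoxy-3-methyl-5-[tri(propan-2-yl)silyloxy]phenyl}-6-methyloct-6-en-2-yn-4-ol (racemic)
Product: 22 (2Z,6E)-2-iodo-8-{2-methoxy-3-methyl-5-[tri(propan-2-yl)silyloxy]phenyl}-6-methylocta-2,6-dien-4-ol (racemic)
Conditions: NaAlH2(OCH2CH2OMe)2, THF, 0 °C to rt; EtOAc; I2, THF, −78 °C
Reagents that add atoms: iodine, II
Why: Hydroxyl-directed trans-hydroalumination of the propargylic alcohol places aluminium on the distal alkyne carbon in a five-membered alkoxyaluminate, and iodinolysis with retention should give the vinyl iodide with iodine cis to the carbinol carbon (2Z).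

**Union and completion**

Step 13
Reactants: 10 (2R,5S)-2,6,6-trimethyl-2-(prop-2-en-1-yl)-3,5-bis(triethylsilyloxy)-5,6-dihydro-2H-pyran; 22 (2Z,6E)-2-iodo-8-{2-methoxy-3-methyl-5-[tri(propan-2-yl)silyloxy]phenyl}-6-methylocta-2,6-dien-4-ol (racemic)
Product: 24 (2E,6Z)-1-{2-methoxy-3-methyl-5-[tri(propan-2-yl)silyloxy]phenyl}-3,7-dimethyl-10-[(2R,5S)-2,6,6-trimethyl-3,5-bis(triethylsilyloxy)-5,6-dihydro-2H-pyran-2-yl]deca-2,6-dien-5-ol (both C5 epimers), via alkylborane 23 (not isolated)
Conditions: 9-BBN, THF, rt; then 22, Pd(dppf)Cl2 (5 mol %), AsPh3, aq. K3PO4, DMF, rt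
Reagents that add atoms: none
Why: B-alkyl Suzuki–Miyaura coupling, in which 9-BBN hydroborates only the terminal alkene (anti-Markovnikov) and the alkylborane couples with the vinyl iodide with retention of the Z geometry under a mild phosphate base that the free hydroxyl and the silyl groups should tolerate.

Step 14
Reactants: 24 (2E,6Z)-1-{2-methoxy-3-methyl-5-[tri(propan-2-yl)silyloxy]phenyl}-3,7-dimethyl-10-[(2R,5S)-2,6,6-trimethyl-3,5-bis(triethylsilyloxy)-5,6-dihydro-2H-pyran-2-yl]deca-2,6-dien-5-ol (both C5 epimers)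
Product: 25 (2E,6Z)-1-{2-methoxy-3-methyl-5-[tri(propan-2-yl)silyloxy]phenyl}-3,7-dimethyl-10-[(2R,5S)-2,6,6-trimethyl-3,5-bis(triethylsilyloxy)-5,6-dihydro-2H-pyran-2-yl]deca-2,6-dien-5-one
Conditions: Dess–Martin periodinane, NaHCO3, CH2Cl2, 0 °C
Reagents that add atoms: none
Why: Dess–Martin oxidation of the allylic alcohol under bicarbonate buffer should give the enone without moving the β,γ-double bond into conjugation or isomerising the Z-enone, and both carbinol epimers converge.

Step 15
Reactants: 25 (2E,6Z)-1-{2-methoxy-3-methyl-5-[tri(propan-2-yl)silyloxy]phenyl}-3,7-dimethyl-10-[(2R,5S)-2,6,6-trimethyl-3,5-bis(triethylsilyloxy)-5,6-dihydro-2H-pyran-2-yl]deca-2,6-dien-5-one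
Product: 26 (2R,5S)-5-hydroxy-2-[(4Z,8E)-10-(5-hydroxy-2-methoxy-3-methylphenyl)-4,8-dimethyl-6-oxodeca-4,8-dien-1-yl]-2,6,6-trimethyloxan-3-one (CNP0268050.1)
Conditions: Bu4NF, AcOH (1:1), THF, 0 °C to rt
Reagents that add atoms: none
Why: Buffered fluoride desilylation cleaves the aryl silyl ether, the silyl enol ether (protonation at C4 regenerates the ring ketone) and the secondary silyl ether under near-neutral conditions that should spare the β-hydroxy ketone and the skipped enone.

**Compound list**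

1 | methyl 2-hydroxy-2-methylpropanoate | COC(=O)C(C)(C)O | starting material
2 | ethyl buta-2,3-dienoate | CCOC(=O)C=C=C | starting material
3 | ethyl (2E)-3-[(1-methoxy-2-methyl-1-oxopropan-2-yl)oxy]but-2-enoate | CCOC(=O)/C=C(\C)OC(C)(C)C(=O)OC | intermediate
4 | ethyl (2E)-3-[(2-methyl-1-oxopropan-2-yl)oxy]but-2-enoate | CCOC(=O)/C=C(\C)OC(C)(C)C=O | intermediate
5 | acetaldehyde | CC=O | starting material
6 | ethyl (2E)-3-{[(3S)-3-hydroxy-2-methyl-5-oxopentan-2-yl]oxy}but-2-enoate | CCOC(=O)/C=C(\C)OC(C)(C)[C@@H](O)CC=O | intermediate (not isolated)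
7 | ethyl 2-[(2R,5S)-5-hydroxy-2,6,6-trimethyl-3-oxooxan-2-yl]acetate | CCOC(=O)C[C@@]1(C)OC(C)(C)[C@@H](O)CC1=O | intermediate
8 | ethyl 2-[(2R,5S)-2,6,6-trimethyl-3,5-bis(triethylsilyloxy)-5,6-dihydro-2H-pyran-2-yl]acetate | CCOC(=O)C[C@@]1(C)OC(C)(C)[C@@H](O[Si](CC)(CC)CC)C=C1O[Si](CC)(CC)CC | intermediate
9 | 2-[(2R,5S)-2,6,6-trimethyl-3,5-bis(triethylsilyloxy)-5,6-dihydro-2H-pyran-2-yl]acetaldehyde | O=CC[C@@]1(C)OC(C)(C)[C@@H](O[Si](CC)(CC)CC)C=C1O[Si](CC)(CC)CC | intermediate
10 | (2R,5S)-2,6,6-trimethyl-2-(prop-2-en-1-yl)-3,5-bis(triethylsilyloxy)-5,6-dihydro-2H-pyran | C=CC[C@@]1(C)OC(C)(C)[C@@H](O[Si](CC)(CC)CC)C=C1O[Si](CC)(CC)CC | intermediate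
11 | 4-methoxy-3-methylphenol | COc1ccc(O)cc1C | starting material
12 | (4-methoxy-3-methylphenoxy)tri(propan-2-yl)silane | COc1ccc(O[Si](C(C)C)(C(C)C)C(C)C)cc1C | intermediate
13 | {2-methoxy-3-methyl-5-[tri(propan-2-yl)silyloxy]phenyl}lithium | COc1c(C)cc(O[Si](C(C)C)(C(C)C)C(C)C)cc1[Li] | intermediate (not isolated)
14 | {2-methoxy-3-methyl-5-[tri(propan-2-yl)silyloxy]phenyl}methanol | COc1c(C)cc(O[Si](C(C)C)(C(C)C)C(C)C)cc1CO | intermediate
15 | [3-(chloromethyl)-4-methoxy-5-methylphenoxy]tri(propan-2-yl)silane | COc1c(C)cc(O[Si](C(C)C)(C(C)C)C(C)C)cc1CCl | intermediate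
16 | but-2-ynal | CC#CC=O | starting material
17 | 3-bromoprop-1-yne | C#CCBr | starting material
18 | bromo(propa-1,2-dien-1-yl)zinc | C=C=C[Zn]Br | intermediate (not isolated)
19 | hepta-1,5-diyn-3-ol (racemic) | CC#CC(O)CC#C | intermediate
20 | dimethyl[(1E)-4-(dimethylalumanyloxy)-2-methylhept-1-en-5-yn-1-yl]alumane (racemic) | CC#CC(O[Al](C)C)C/C(C)=C/[Al](C)C | intermediate (not isolated)
21 | (6E)-8-{2-methoxy-3-methyl-5-[tri(propan-2-yl)silyloxy]phenyl}-6-methyloct-6-en-2-yn-4-ol (racemic) | COc1c(C)cc(O[Si](C(C)C)(C(C)C)C(C)C)cc1C/C=C(\C)CC(O)C#CC | intermediate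
22 | (2Z,6E)-2-iodo-8-{2-methoxy-3-methyl-5-[tri(propan-2-yl)silyloxy]phenyl}-6-methylocta-2,6-dien-4-ol (racemic) | COc1c(C)cc(O[Si](C(C)C)(C(C)C)C(C)C)cc1C/C=C(\C)CC(O)/C=C(/C)I | intermediate
23 | 9-{3-[(2R,5S)-2,6,6-trimethyl-3,5-bis(triethylsilyloxy)-5,6-dihydro-2H-pyran-2-yl]propyl}-9-borabicyclo[3.3.1]nonane | C1CC2CCCC(C1)B2CCC[C@@]3(C)OC(C)(C)[C@@H](O[Si](CC)(CC)CC)C=C3O[Si](CC)(CC)CC | intermediate (not isolated)
24 | (2E,6Z)-1-{2-methoxy-3-methyl-5-[tri(propan-2-yl)silyloxy]phenyl}-3,7-dimethyl-10-[(2R,5S)-2,6,6-trimethyl-3,5-bis(triethylsilyloxy)-5,6-dihydro-2H-pyran-2-yl]deca-2,6-dien-5-ol (both C5 epimers) | COc1c(C)cc(O[Si](C(C)C)(C(C)C)C(C)C)cc1C/C=C(\C)CC(O)/C=C(/C)CCC[C@@]2(C)OC(C)(C)[C@@H](O[Si](CC)(CC)CC)C=C2O[Si](CC)(CC)CC | intermediate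
25 | (2E,6Z)-1-{2-methoxy-3-methyl-5-[tri(propan-2-yl)silyloxy]phenyl}-3,7-dimethyl-10-[(2R,5S)-2,6,6-trimethyl-3,5-bis(triethylsilyloxy)-5,6-dihydro-2H-pyran-2-yl]deca-2,6-dien-5-one | COc1c(C)cc(O[Si](C(C)C)(C(C)C)C(C)C)cc1C/C=C(\C)CC(=O)/C=C(/C)CCC[C@@]2(C)OC(C)(C)[C@@H](O[Si](CC)(CC)CC)C=C2O[Si](CC)(CC)CC | intermediate
26 | (2R,5S)-5-hydroxy-2-[(4Z,8E)-10-(5-hydroxy-2-methoxy-3-methylphenyl)-4,8-dimethyl-6-oxodeca-4,8-dien-1-yl]-2,6,6-trimethyloxan-3-one | COc1c(C)cc(O)cc1C/C=C(\C)CC(=O)/C=C(/C)CCC[C@@]1(C)OC(C)(C)[C@@H](O)CC1=O | target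

**Count.** Total steps: 15. Longest linear sequence: 9 steps (steps 1–6 and 13–15).

**Steps most likely to fail**

Step 3. The unprotected β-hydroxy aldehyde may be lost to retro-aldol, dehydration or hemiacetal oligomerisation before the carbene closes the ring, the closure onto the donor-substituted, fully substituted acceptor carbon may be sluggish, or the two catalytic cycles may interfere. The fallback sets out from 4 and comes back at 8, making the two bonds in separate, isolable stages on a silyl-protected substrate. A Mukaiyama aldol of 4 with 1-(ethylsulfanyl)-1-(triethylsilyloxy)ethene under Ti(OiPr)4/BINOL catalysis (the ligand enantiomer that gives the (3S) adduct, Et2O, −20 °C) should give ethyl (2E)-3-{[(3S)-5-(ethylsulfanyl)-2-methyl-5-oxo-3-(triethylsilyloxy)pentan-2-yl]oxy}but-2-enoate F1, isolated as the silyl ether (any free carbinol being capped with Et3SiCl/imidazole before chromatography). iBu2AlH at −78 °C should reduce the thioester to ethyl (2E)-3-{[(3S)-2-methyl-5-oxo-3-(triethylsilyloxy)pentan-2-yl]oxy}but-2-enoate F2. This aldehyde cannot eliminate or oligomerise, so it can be closed with the same chiral triazolium salt and iPr2NEt in toluene, with warming if needed and free of amine and acetaldehyde, to ethyl 2-[(2R,5S)-2,6,6-trimethyl-3-oxo-5-(triethylsilyloxy)oxan-2-yl]acetate F3. Et3SiOTf/Et3N then converts F3 into 8.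

Step 13. The aqueous base needed for boron-to-palladium transfer may hydrolyse the silyl enol ether and then trigger E1cB loss of the β-silyloxy group, or slow transmetalation may let β-hydride elimination compete. The fallback sets out from 10 and comes back at 24, replacing the base-mediated boron coupling by a base-free Negishi coupling. Hydroboration of 10 with Et2BH should give diethyl{3-[(2R,5S)-2,6,6-trimethyl-3,5-bis(triethylsilyloxy)-5,6-dihydro-2H-pyran-2-yl]propyl}borane F4, and boron–zinc exchange with Zn(iPr)2 should give (propan-2-yl){3-[(2R,5S)-2,6,6-trimethyl-3,5-bis(triethylsilyloxy)-5,6-dihydro-2H-pyran-2-yl]propyl}zinc F5. Alcohol 22 is first converted with ZnEt2 into ethyl{[(2Z,6E)-2-iodo-8-{2-methoxy-3-methyl-5-[tri(propan-2-yl)silyloxy]phenyl}-6-methylocta-2,6-dien-4-yl]oxy}zinc F6, and Pd(PPh3)4-catalysed coupling of F5 with F6 in THF at rt, followed by aqueous work-up, should return 24 with retention of the Z geometry.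

Step 1. The tertiary, ester-flanked hydroxyl may add too slowly to the amine-activated allenoate, which then oligomerises. The fallback sets out from 1 and comes back at 3, replacing amine catalysis on the allene by anionic conjugate addition to an alkynoate. Deprotonation of 1 with NaH in THF gives sodium 1-methoxy-2-methyl-1-oxopropan-2-olate F7, which should add to commercial ethyl but-2-ynoate at 0 °C; quenching with NH4Cl gives 3, the E isomer being the thermodynamic one.

**Further compounds**

F1 | step 3 | ethyl (2E)-3-{[(3S)-5-(ethylsulfanyl)-2-methyl-5-oxo-3-(triethylsilyloxy)pentan-2-yl]oxy}but-2-enoate | CCOC(=O)/C=C(\C)OC(C)(C)[C@@H](O[Si](CC)(CC)CC)CC(=O)SCC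
F2 | step 3 | ethyl (2E)-3-{[(3S)-2-methyl-5-oxo-3-(triethylsilyloxy)pentan-2-yl]oxy}but-2-enoate | CCOC(=O)/C=C(\C)OC(C)(C)[C@@H](O[Si](CC)(CC)CC)CC=O
F3 | step 3 | ethyl 2-[(2R,5S)-2,6,6-trimethyl-3-oxo-5-(triethylsilyloxy)oxan-2-yl]acetate | CCOC(=O)C[C@@]1(C)OC(C)(C)[C@@H](O[Si](CC)(CC)CC)CC1=O
F4 | step 13 | diethyl{3-[(2R,5S)-2,6,6-trimethyl-3,5-bis(triethylsilyloxy)-5,6-dihydro-2H-pyran-2-yl]propyl}borane | CCB(CC)CCC[C@@]1(C)OC(C)(C)[C@@H](O[Si](CC)(CC)CC)C=C1O[Si](CC)(CC)CC
F5 | step 13 | (propan-2-yl){3-[(2R,5S)-2,6,6-trimethyl-3,5-bis(triethylsilyloxy)-5,6-dihydro-2H-pyran-2-yl]propyl}zinc | CC(C)[Zn]CCC[C@@]1(C)OC(C)(C)[C@@H](O[Si](CC)(CC)CC)C=C1O[Si](CC)(CC)CC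
F6 | step 13 | ethyl{[(2Z,6E)-2-iodo-8-{2-methoxy-3-methyl-5-[tri(propan-2-yl)silyloxy]phenyl}-6-methylocta-2,6-dien-4-yl]oxy}zinc | COc1c(C)cc(O[Si](C(C)C)(C(C)C)C(C)C)cc1C/C=C(\C)CC(O[Zn]CC)/C=C(/C)I
F7 | step 1 | sodium 1-methoxy-2-methyl-1-oxopropan-2-olate | COC(=O)C(C)(C)[O-].[Na+]
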